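# Proposed synthesis of CNP0263064.1: (2S)-2-[2-geranyl-3,4-dihydroxyphenyl]-7-hydroxychroman-4-one

## The problem

The target is a (2S)-flavanone: a chroman-4-one (ring A fused to the pyranone ring C through C4a–C8a) with a free 7-hydroxyl, whose C2 carries ring B, a catechol with a geranyl chain at C2′ wedged between the C1′–C2 bond and the C3′ hydroxyl. C2 is the only stereocentre, so nothing in the molecule can relay its configuration. It has to come from a reagent, and once the C4 ketone and the O1 aryl ether are both in place it can be lost by base-induced retro-oxa-Michael opening to the 2′-hydroxychalcone. The geranyl chain brings two trisubstituted alkenes, one of fixed E geometry, which exclude hydrogenation, ozonolysis, free borane and strong acid; under acid the neighbouring C3′ hydroxyl can add to the first alkene to give a chroman. Ring B is 1,2,3,4-tetrasubstituted, and the chain has to be delivered to its most hindered position. Three phenols are present, two of them an oxidation-prone catechol, and their masks must survive strong base yet leave under conditions that spare the alkenes and C2. The feature on which the plan rests is the substitution pattern of ring A. The C7 hydroxyl, the C8a ether oxygen and the C4 acyl carbon on C4a sit where a vinylketene–ynol ether benzannulation places the ketene oxygen, the alkynyl ether oxygen and the ketene α-substituent. C5, C6 and C8 carry only hydrogen (a bare vinyl group and a terminal alkyne), and the three-atom chain O1–C2–C3 that links C8a to C4 makes the annulation intramolecular, so it closes ring C as well.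

## Retrosynthesis

**Target 27 to flavanone 26.** The two acetal C–O bonds at O3′ and O4′ are cut; the 7-hydroxyl needs no mask because the key step delivers it free. Methoxymethyl (MOM) ethers are preferred to silyl ethers (unsafe towards KH and n-BuLi, and removed by basic fluoride that endangers C2), to benzyl ethers (hydrogenolysis would reduce the alkenes) and to methyl ethers (BBr3). The forward step only has to be acidic enough for acetal cleavage and mild enough for the geranyl chain.

**Flavanone 26 to diazo diketone 21.** Four bonds are cut at once: C4a–C5, C4a–C8a, C7–C8 and C6–C7. Ring A is taken apart into a vinyl group, a diazo carbon and the two carbons of an ethynyl ether, and ring C opens with it. The neighbouring cuts (O1–C2 by chalcone cyclisation, O1–C8a by arylation, C4–C4a by Friedel–Crafts acylation) each form one bond, need a finished ring A building block, and bring base, hot metal catalysis or strong acid next to C2. Precursor 21 is acyclic and carries only the spectator stereocentre. The forward reaction must make the vinyl group, not the alkyl chain, migrate in the Wolff step, and must make the ketene C=C bond, not the acylketene oxadiene, add to the alkyne, all below the temperature at which the ynol ether fragments.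

**Diazo diketone 21 to aldehyde 16 and diazo ketone 19.** The C4–C4a bond is cut; forward, the lithiated acyldiazomethane 19 adds to 16 to give carbinol 20, which is oxidised. This puts the diazo group in place without passing through an enolisable vinyl 1,3-diketone and without amine base at room temperature, which would expel the ynolate from the β-alkynyloxy carbonyl compounds. Diazo ketone 19 comes from methyl vinyl ketone 17 by detrifluoroacetylative diazo transfer through diketone 18.

**Aldehyde 16 to alcohol 10 and trichloroethylene 11.** The O–C(sp) bond of the ynol ether is cut, and both alkyne carbons come from 11 through dichlorovinyl ether 12 and acetylide 13. This step needs KH and n-BuLi, so it must precede every carbonyl group; C4 therefore travels as a primary triisopropylsilyl (TIPS) ether (14), is unmasked (15) and oxidised (16). TIPS is chosen over smaller silyl groups because it should not migrate to the neighbouring potassium alkoxide.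

**Alcohol 10 to aryl bromide 5 and aldehyde 6.** The C2–H bond and the C1′–C2 bond are cut. Ketone 9 is reduced by an oxazaborolidine catalyst whose facial sense for aryl alkyl ketones is well established; 9 comes from racemic carbinol 8, made by adding aryllithium 7 to aldehyde 6. An auxiliary-based acetate aldol on the corresponding benzaldehyde would need four steps (formylation, aldol, reduction, silylation) for the same compound; this sequence needs three.

**Aryl bromide 5 to bromide 2, geranyl bromide 3 and 4-bromocatechol 1.** The aryl–geranyl bond is cut. In 2 the ring hydrogen flanked by OMOM and Br is the most acidic, so an amide base gives aryllithium 4 at the required position, and copper-mediated allylation with 3 installs the chain. The bromine then becomes the handle for the C1′–C2 bond. Electrophilic geranylation or a Claisen route would not reach this position selectively.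

## Roads not taken

**Alternative 1:** Ring B by Diels–Alder benzannulation. The cut is through C1′–C2′ and C5′–C6′. Forward, (6E)-7,11-dimethyldodeca-6,10-diene-2,3-dione A1 is converted into its bis(silyloxy)diene A2, which adds to a propiolate ester; DDQ in the same flask aromatises the adduct to methyl 2-geranyl-3,4-bis(tert-butyldimethylsilyloxy)benzoate A3.
- Merit: the four contiguous substituents of ring B are fixed by construction, with no ortho-bromoaryllithium on the way. In this respect it is cleaner than steps 1 and 2 of the chosen plan.
- Weak points: the two silyloxy groups of A2 cancel each other's directing effect, so regiochemistry rests on the alkyl terminus alone. The substituted diene terminus reacts sluggishly unless the enol ether geometry is controlled. DDQ can attack the doubly allylic positions.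
- Scope: A3 solves only ring B. Rings A and C and the stereocentre remain, and the silyl ethers would have to be exchanged before any strongly basic step.
- Comparison: the chosen plan reaches the equivalent building block 5 in two steps from 1, and spends its novelty on rings A and C, where more bonds are gained.

**Alternative 2:** Copper-catalysed O-arylation closing O1–C8a. Forward, the diol (1S,3S)-3-[2-bromo-4-(methoxymethoxy)phenyl]-1-[2-geranyl-3,4-bis(methoxymethoxy)phenyl]propane-1,3-diol A4 is cyclised with CuI, 1,10-phenanthroline and Cs2CO3 to (2S,4S)-2-[2-geranyl-3,4-bis(methoxymethoxy)phenyl]-7-(methoxymethoxy)chroman-4-ol A5, which is then oxidised and deprotected.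
- Merit: every step is known chemistry, the C2–O bond is never broken, and C4 is an alcohol during the basic step, so C2 cannot epimerise. This is the more reliable road and would probably not be longer.
- Weak points: A4 needs its own stereocontrolled assembly from two aryl fragments. The hindered secondary benzylic alkoxide must couple at about 110 °C next to the geranyl group. Two further steps follow the ring closure.
- Comparison: the chosen plan sets against this reliability one operation that forms four carbon–carbon bonds and two rings under neutral conditions at or below 80 °C and releases the 7-hydroxyl unprotected. It accepts in return a key step without direct precedent.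

**Alternative 3:** Carbenoid C–H insertion closing C2–C3. Forward, a chiral dirhodium tetracarboxylate converts 2-diazo-1-[2-{[2-geranyl-3,4-bis(methoxymethoxy)phenyl]methoxy}-4-(methoxymethoxy)phenyl]ethan-1-one A6 into a carbenoid at C3 that inserts into one enantiotopic C2–H bond, giving (S)-2-[2-geranyl-3,4-bis(methoxymethoxy)phenyl]-7-(methoxymethoxy)chroman-4-one A7.
- Merit: it is the shortest road. A6 is achiral and comes from a simple benzyl ether, and ring closure and stereocentre are created together.
- Weak points: attack of the ether oxygen O1 on the carbenoid gives a five-membered oxonium ylide that rearranges to a 2-benzylbenzofuran-3-one, the usual course for 2-alkoxyaryl diazo ketones. Acceptor-only carbenoids give modest enantioselectivity. The doubly activated benzylic–allylic CH2 and the alkenes of the geranyl chain are further targets.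
- Comparison: in step count this road beats the chosen plan. The chosen plan sets against it a stereocentre installed by a dependable reagent-controlled reduction before the key step, and a key step whose periselectivity is enforced by the geometry of the tether, not by the choice of catalyst.

Key step: step 12

## Conventions and assumption

- geranyl = (2E)-3,7-dimethylocta-2,6-dien-1-yl; MOM = methoxymethyl; TIPS = triisopropylsilyl.
- Flavanone numbering (O1, C2, C3, C4, C4a, C5–C8, C8a; ring B primed) is used for all intermediates.
- Assumption: 3-(triisopropylsilyloxy)propanal (6) is taken as a purchasable building block; if it has to be made, monosilylation of propane-1,3-diol and oxidation give it in two routine steps.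

## Route

Step 1
Reactants: 1 4-bromocatechol
Product: 2 4-bromo-1,2-bis(methoxymethoxy)benzene
Conditions: MOMCl, i-Pr2NEt, CH2Cl2, 0 °C to rt
Reagents that add atoms: chloromethyl methyl ether, COCCl
Why: O-alkylation of both phenols with an α-chloro ether and a hindered amine base. The MOM acetals withstand KH and organolithiums, direct the metalation of step 2 and leave with mild acid at the end.

Step 2
Reactants: 2 4-bromo-1,2-bis(methoxymethoxy)benzene; 3 geranyl bromide
Product: 5 1-bromo-2-geranyl-3,4-bis(methoxymethoxy)benzene, via aryllithium 4 (not isolated)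
Conditions: LiN(i-Pr)2, THF, –78 °C; CuBr·SMe2, –78 °C; then 3, –78 to –20 °C
Reagents that add atoms: none
Why: Directed ortho-metalation: the amide base removes the ring proton flanked by OMOM and Br, the most acidic one, without exchanging the bromide. Transmetalation to copper at –78 °C should suppress loss of LiBr to an aryne, and the arylcopper should couple with the primary allylic bromide at its α-carbon with the E alkene unchanged.

Step 3
Reactants: 5 1-bromo-2-geranyl-3,4-bis(methoxymethoxy)benzene; 6 3-(triisopropylsilyloxy)propanal
Product: 8 rac-1-[2-geranyl-3,4-bis(methoxymethoxy)phenyl]-3-(triisopropylsilyloxy)propan-1-ol, via aryllithium 7 (not isolated)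
Conditions: n-BuLi, THF, –78 °C; then 6, –78 °C; aq NH4Cl
Reagents that add atoms: none
Why: Bromine–lithium exchange is far faster than any deprotonation at –78 °C, and 1,2-addition of the aryllithium to the aldehyde forms the C1′–C2 bond. The carbinol is made racemic on purpose, since step 5 sets it.

Step 4
Reactants: 8 rac-1-[2-geranyl-3,4-bis(methoxymethoxy)phenyl]-3-(triisopropylsilyloxy)propan-1-ol
Product: 9 1-[2-geranyl-3,4-bis(methoxymethoxy)phenyl]-3-(triisopropylsilyloxy)propan-1-one
Conditions: Dess–Martin periodinane, NaHCO3, CH2Cl2, rt
Reagents that add atoms: none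
Why: Dess–Martin oxidation of a secondary benzylic alcohol under buffered conditions; alkenes, MOM acetals and the silyl ether should be untouched.

Step 5
Reactants: 9 1-[2-geranyl-3,4-bis(methoxymethoxy)phenyl]-3-(triisopropylsilyloxy)propan-1-one
Product: 10 (S)-1-[2-geranyl-3,4-bis(methoxymethoxy)phenyl]-3-(triisopropylsilyloxy)propan-1-ol
Conditions: (R)-1-methyl-3,3-diphenyltetrahydro-1H,3H-pyrrolo[1,2-c][1,3,2]oxazaborole (20 mol %), catecholborane, PhMe, –78 to –40 °C; MeOH, then aq NaOH
Reagents that add atoms: none
Why: Corey–Bakshi–Shibata reduction: with the aryl group as the large substituent, the (R)-catalyst delivers hydride to the Re face of the ketone, the established sense for aryl alkyl ketones, and sets the (S)-carbinol that becomes C2. Catecholborane at low temperature should not hydroborate the geranyl alkenes.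

Step 6
Reactants: 10 (S)-1-[2-geranyl-3,4-bis(methoxymethoxy)phenyl]-3-(triisopropylsilyloxy)propan-1-ol; 11 trichloroethylene
Product: 14 (S)-1-[1-(ethynyloxy)-3-(triisopropylsilyloxy)propyl]-2-geranyl-3,4-bis(methoxymethoxy)benzene, via dichlorovinyl ether 12 (not isolated), via lithium alkynyl ether 13 (not isolated)
Conditions: KH, THF, 0 °C to rt; 11, –50 °C to rt; n-BuLi (2.5 equiv), –78 to –40 °C; MeOH, –78 °C
Reagents that add atoms: none
Why: Trichloroethylene route to alkynyl ethers: the potassium alkoxide adds to dichloroacetylene formed in situ to give the (E)-1,2-dichlorovinyl ether 12, and n-BuLi then eliminates HCl and exchanges the remaining chlorine to give acetylide 13, which methanol protonates. The C2–O bond is never broken, so the S configuration is kept. TIPS is used because it should not migrate to the neighbouring potassium alkoxide.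

Step 7
Reactants: 14 (S)-1-[1-(ethynyloxy)-3-(triisopropylsilyloxy)propyl]-2-geranyl-3,4-bis(methoxymethoxy)benzene
Product: 15 (S)-3-(ethynyloxy)-3-[2-geranyl-3,4-bis(methoxymethoxy)phenyl]propan-1-ol
Conditions: Bu4NF, THF, 0 °C to rt; H2O
Reagents that add atoms: none
Why: Fluoride cleavage of the primary silyl ether. Alkynyl ethers, MOM acetals and alkenes are inert to the reagent and no acid is involved.

Step 8
Reactants: 15 (S)-3-(ethynyloxy)-3-[2-geranyl-3,4-bis(methoxymethoxy)phenyl]propan-1-ol
Product: 16 (S)-3-(ethynyloxy)-3-[2-geranyl-3,4-bis(methoxymethoxy)phenyl]propanal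
Conditions: Dess–Martin periodinane, NaHCO3, CH2Cl2, 0 °C
Reagents that add atoms: none
Why: Dess–Martin oxidation, buffered so that the acetic acid released cannot add to the alkynyl ether. The β-alkynyloxy aldehyde is used at once, because base would expel the ynolate.

Step 9
Reactants: 17 methyl vinyl ketone
Product: 19 1-diazobut-3-en-2-one, via trifluoroacetyl diketone 18 (not isolated)
Conditions: LiN(SiMe3)2, THF, –78 °C; CF3CO2CH2CF3, –78 °C; dilute HCl work-up; then MsN3, Et3N, H2O, MeCN, rt
Reagents that add atoms: methanesulfonyl azide, CS(=O)(=O)N=[N+]=[N-]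
Why: Detrifluoroacetylative diazo transfer, a variant of the Regitz diazo transfer: the kinetic enolate of the enone is trifluoroacetylated, and the activated diketone 18 takes the diazo group from the sulfonyl azide with loss of the trifluoroacetyl group. This avoids exposing an acryloyl chloride to diazomethane; the product is kept as a cold solution.

Step 10
Reactants: 16 (S)-3-(ethynyloxy)-3-[2-geranyl-3,4-bis(methoxymethoxy)phenyl]propanal; 19 1-diazobut-3-en-2-one
Product: 20 (1S)-4-diazo-1-(ethynyloxy)-1-[2-geranyl-3,4-bis(methoxymethoxy)phenyl]-3-hydroxyhept-6-en-5-one (both epimers at the carbinol carbon)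
Conditions: 19, LiN(SiMe3)2, THF, –78 °C; then 16, –78 °C; aq NH4Cl
Reagents that add atoms: none
Why: Aldol-type addition of a lithiated acyldiazomethane to an aldehyde forms the C4–C4a bond; at –78 °C addition should outrun enolisation of the aldehyde. The new carbinol centre forms without control and is removed in step 11.

Step 11
Reactants: 20 (1S)-4-diazo-1-(ethynyloxy)-1-[2-geranyl-3,4-bis(methoxymethoxy)phenyl]-3-hydroxyhept-6-en-5-one
Product: 21 (S)-4-diazo-1-(ethynyloxy)-1-[2-geranyl-3,4-bis(methoxymethoxy)phenyl]hept-6-ene-3,5-dione
Conditions: Dess–Martin periodinane, NaHCO3, CH2Cl2, 0 °C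
Reagents that add atoms: none
Why: Dess–Martin oxidation of an α-diazo-β-hydroxy ketone, an established entry to unsymmetrical 2-diazo-1,3-diketones. The diazo group and the alkynyl ether tolerate the neutral oxidant, and the product is kept cold and used promptly.

Step 12
Reactants: 21 (S)-4-diazo-1-(ethynyloxy)-1-[2-geranyl-3,4-bis(methoxymethoxy)phenyl]hept-6-ene-3,5-dione
Product: 26 (S)-2-[2-geranyl-3,4-bis(methoxymethoxy)phenyl]-7-hydroxychroman-4-one, via acylvinylketene 22 (not isolated), via bicyclic vinylcyclobutenone 23 (not isolated), via dienylketene 24 (not isolated), via cyclohexadienone 25 (not isolated)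
Conditions: hν (350 nm lamps, Pyrex), degassed PhMe (0.003 M), 0 °C; then 80 °C in the dark
Reagents that add atoms: none
Why: Proposed new method: light expels N2 from the diazo diketone with 1,2-shift of the vinyl group (C4a–C5) to give acyl(vinyl)ketene 22; the closest known reaction type is the photochemical Wolff variant of the vinylketene–alkyne (Danheiser) benzannulation, so far only intermolecular and without an acyl group on the ketene. The nucleophilic terminal carbon of the ynol ether attacks the ketene carbonyl carbon (C7–C8) and the oxygen-bearing carbon bonds to the ketene α-carbon (C4a–C8a); this intramolecular [2+2] cycloaddition closes ring C, six-membered because of the three-atom C3–C2–O1 tether, as the fused cyclobutenone 23. Ring A follows by thermal 4π electrocyclic opening of 23 to dienylketene 24, 6π electrocyclisation (C6–C7) to dienone 25 and tautomerisation to the phenol. No new stereocentre survives, since the quaternary C4a of 23 becomes sp2, and C2 is a spectator because its bonds to O1 and C3 are never broken. The step needs vinyl rather than alkyl migration: the small, planar vinyl group is expected to lie anti to the departing N2 in the favoured conformer and to migrate with π participation, whereas the branched chain on C4 is the bulkier acyl substituent. It needs addition across the ketene C=C bond rather than across the acylketene oxadiene: a [4+2] addition would join the C4 oxygen to C8a, which already carries O1 of the same tether, and would give a bridged pyranone with two bridgehead double bonds, so only the [2+2] mode is geometrically open. It needs the vinyl and ketene arms cis for the 6π closure, and ring C enforces this by holding C4 and O1 cis on the C4a=C8a bond of 24. High dilution and irradiation at 0 °C should keep the acylketene from dimerising and the heat-sensitive ynol ether intact until it is consumed; only then is the solution warmed.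

Step 13
Reactants: 26 (S)-2-[2-geranyl-3,4-bis(methoxymethoxy)phenyl]-7-hydroxychroman-4-one
Product: 27 (S)-2-[2-geranyl-3,4-dihydroxyphenyl]-7-hydroxychroman-4-one (CNP0263064.1)
Conditions: 3 M aq HCl, MeOH, 40 °C
Reagents that add atoms: none
Why: Acid-catalysed acetal methanolysis removes both MOM groups. The flavanone stereocentre epimerises by base-induced ring opening and should be stable to dilute acid, and the low temperature is meant to spare the geranyl chain from cyclisation onto the C3′ hydroxyl.

## Compound list

1 | 4-bromocatechol (4-bromobenzene-1,2-diol) | Oc1ccc(Br)cc1O | starting material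
2 | 4-bromo-1,2-bis(methoxymethoxy)benzene | COCOc1ccc(Br)cc1OCOC | intermediate
3 | geranyl bromide, (2E)-1-bromo-3,7-dimethylocta-2,6-diene | CC(C)=CCC/C(C)=C/CBr | starting material
4 | [6-bromo-2,3-bis(methoxymethoxy)phenyl]lithium | [Li]c1c(Br)ccc(OCOC)c1OCOC | intermediate (not isolated)
5 | 1-bromo-2-geranyl-3,4-bis(methoxymethoxy)benzene | CC(C)=CCC/C(C)=C/Cc1c(Br)ccc(OCOC)c1OCOC | intermediate
6 | 3-(triisopropylsilyloxy)propanal | O=CCCO[Si](C(C)C)(C(C)C)C(C)C | starting material
7 | [2-geranyl-3,4-bis(methoxymethoxy)phenyl]lithium | CC(C)=CCC/C(C)=C/Cc1c([Li])ccc(OCOC)c1OCOC | intermediate (not isolated)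
8 | rac-1-[2-geranyl-3,4-bis(methoxymethoxy)phenyl]-3-(triisopropylsilyloxy)propan-1-ol | CC(C)=CCC/C(C)=C/Cc1c(C(O)CCO[Si](C(C)C)(C(C)C)C(C)C)ccc(OCOC)c1OCOC | intermediate
9 | 1-[2-geranyl-3,4-bis(methoxymethoxy)phenyl]-3-(triisopropylsilyloxy)propan-1-one | CC(C)=CCC/C(C)=C/Cc1c(C(=O)CCO[Si](C(C)C)(C(C)C)C(C)C)ccc(OCOC)c1OCOC | intermediate
10 | (S)-1-[2-geranyl-3,4-bis(methoxymethoxy)phenyl]-3-(triisopropylsilyloxy)propan-1-ol | CC(C)=CCC/C(C)=C/Cc1c([C@@H](O)CCO[Si](C(C)C)(C(C)C)C(C)C)ccc(OCOC)c1OCOC | intermediate
11 | trichloroethylene | ClC=C(Cl)Cl | starting material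
12 | (S)-1-{1-[(E)-1,2-dichloroethenyloxy]-3-(triisopropylsilyloxy)propyl}-2-geranyl-3,4-bis(methoxymethoxy)benzene | CC(C)=CCC/C(C)=C/Cc1c([C@@H](O/C(Cl)=C\Cl)CCO[Si](C(C)C)(C(C)C)C(C)C)ccc(OCOC)c1OCOC | intermediate (not isolated)
13 | lithium acetylide of 14, (S)-ArCH(OC≡CLi)CH2CH2OTIPS with Ar = 2-geranyl-3,4-bis(methoxymethoxy)phenyl | CC(C)=CCC/C(C)=C/Cc1c([C@@H](OC#C[Li])CCO[Si](C(C)C)(C(C)C)C(C)C)ccc(OCOC)c1OCOC | intermediate (not isolated)
14 | (S)-1-[1-(ethynyloxy)-3-(triisopropylsilyloxy)propyl]-2-geranyl-3,4-bis(methoxymethoxy)benzene | CC(C)=CCC/C(C)=C/Cc1c([C@@H](OC#C)CCO[Si](C(C)C)(C(C)C)C(C)C)ccc(OCOC)c1OCOC | intermediate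
15 | (S)-3-(ethynyloxy)-3-[2-geranyl-3,4-bis(methoxymethoxy)phenyl]propan-1-ol | CC(C)=CCC/C(C)=C/Cc1c([C@@H](OC#C)CCO)ccc(OCOC)c1OCOC | intermediate
16 | (S)-3-(ethynyloxy)-3-[2-geranyl-3,4-bis(methoxymethoxy)phenyl]propanal | CC(C)=CCC/C(C)=C/Cc1c([C@@H](OC#C)CC=O)ccc(OCOC)c1OCOC | intermediate
17 | methyl vinyl ketone (but-3-en-2-one) | CC(=O)C=C | starting material
18 | 1,1,1-trifluorohex-5-ene-2,4-dione | C=CC(=O)CC(=O)C(F)(F)F | intermediate (not isolated)
19 | 1-diazobut-3-en-2-one | C=CC(=O)C=[N+]=[N-] | intermediate
20 | (1S)-4-diazo-1-(ethynyloxy)-1-[2-geranyl-3,4-bis(methoxymethoxy)phenyl]-3-hydroxyhept-6-en-5-one, both C3 epimers | CC(C)=CCC/C(C)=C/Cc1c([C@@H](OC#C)CC(O)C(=[N+]=[N-])C(=O)C=C)ccc(OCOC)c1OCOC | intermediate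
21 | (S)-4-diazo-1-(ethynyloxy)-1-[2-geranyl-3,4-bis(methoxymethoxy)phenyl]hept-6-ene-3,5-dione | CC(C)=CCC/C(C)=C/Cc1c([C@@H](OC#C)CC(=O)C(=[N+]=[N-])C(=O)C=C)ccc(OCOC)c1OCOC | intermediate
22 | (S)-2-ethenyl-5-(ethynyloxy)-5-[2-geranyl-3,4-bis(methoxymethoxy)phenyl]-1-oxopent-1-en-3-one (acyl vinyl ketene) | CC(C)=CCC/C(C)=C/Cc1c([C@@H](OC#C)CC(=O)C(C=C)=C=O)ccc(OCOC)c1OCOC | intermediate (not isolated)
23 | (3S)-6-ethenyl-3-[2-geranyl-3,4-bis(methoxymethoxy)phenyl]-2-oxabicyclo[4.2.0]oct-1(8)-ene-5,7-dione, C6 epimers | CC(C)=CCC/C(C)=C/Cc1c([C@@H]2CC(=O)C3(C=C)C(=O)C=C3O2)ccc(OCOC)c1OCOC | intermediate (not isolated)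
24 | (S)-5-ethenyl-2-[2-geranyl-3,4-bis(methoxymethoxy)phenyl]-6-(2-oxoethenyl)-2,3-dihydro-4H-pyran-4-one | CC(C)=CCC/C(C)=C/Cc1c([C@@H]2CC(=O)C(C=C)=C(C=C=O)O2)ccc(OCOC)c1OCOC | intermediate (not isolated)
25 | (S)-2-[2-geranyl-3,4-bis(methoxymethoxy)phenyl]-2,3-dihydro-4H-chromene-4,7(6H)-dione | CC(C)=CCC/C(C)=C/Cc1c([C@@H]2CC(=O)C3=CCC(=O)C=C3O2)ccc(OCOC)c1OCOC | intermediate (not isolated)
26 | (S)-2-[2-geranyl-3,4-bis(methoxymethoxy)phenyl]-7-hydroxychroman-4-one | CC(C)=CCC/C(C)=C/Cc1c([C@@H]2CC(=O)c3ccc(O)cc3O2)ccc(OCOC)c1OCOC | intermediate
27 | (S)-2-[2-geranyl-3,4-dihydroxyphenyl]-7-hydroxychroman-4-one (CNP0263064.1) | CC(C)=CCC/C(C)=C/Cc1c([C@@H]2CC(=O)c3ccc(O)cc3O2)ccc(O)c1O | target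

## Step count and least certain steps

Total: 13 steps. Longest linear sequence: 12 steps (steps 1–8 and 10–13); step 9 prepares reagent 19.

**Step 12 (key step).**
- The alkyl chain may migrate in place of the vinyl group, since photochemical Wolff rearrangements of unsymmetrical 2-diazo-1,3-diketones discriminate poorly between the two acyl substituents.
- Carbene-type addition to the alkyne may compete with rearrangement.
- The ynol ether can be lost by retro-ene fragmentation if the solution warms before the [2+2] step.
- The diazo group may add thermally to the tethered alkyne on storage.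
- Moisture or dimerisation may intercept the acylketene.
- Fallback, by known chemistry, from aryl bromide 5 to target 27: bromine–lithium exchange of 5 and quenching with B(OMe)3 give [2-geranyl-3,4-bis(methoxymethoxy)phenyl]boronic acid F1. Commercial 7-hydroxychromen-4-one is converted with MOMCl into 7-(methoxymethoxy)chromen-4-one F2. Asymmetric 1,4-addition of F1 to F2, catalysed by [RhCl(C2H4)2]2 and a chiral diene ligand in aqueous KOH–dioxane, with the ligand enantiomer chosen on a model to deliver the S product, gives (S)-2-[2-geranyl-3,4-bis(methoxymethoxy)phenyl]-7-(methoxymethoxy)chroman-4-one F3. The conditions of step 13 then remove three MOM groups to give 27. The ortho-geranyl group will slow this addition, which is why it is held in reserve.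

**Step 6.**
- Addition of the hindered secondary alkoxide to dichloroacetylene may be incomplete.
- The silyl group may still migrate to the alkoxide.
- The benzylic alkynyl ether may ionise or fragment during work-up.
- Fallback from alcohol 10 to ynol ether 14 without a potassium alkoxide: formylation of 10 with formic acetic anhydride and pyridine gives (S)-1-[2-geranyl-3,4-bis(methoxymethoxy)phenyl]-3-(triisopropylsilyloxy)propyl formate F4. Dichloro-olefination of the formate carbonyl with PPh3 and CCl4 gives the 2,2-dichloroethenyl ether F5. n-BuLi at –78 °C followed by methanol converts F5 into 14.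

**Step 10 (with the reagent from step 9).**
- The vinyl diazo ketone 19 may be consumed by conjugate addition or dipolar cycloaddition with itself before it meets the aldehyde.
- The aldehyde may be enolised, with β-elimination of the alkynyloxy group.
- Fallback from aldehyde 16 and methyl vinyl ketone 17 to diazo diketone 21, with the diazo group introduced last: the kinetic lithium enolate of 17 (LiN(i-Pr)2, –78 °C) adds to 16 to give (7S)-7-(ethynyloxy)-7-[2-geranyl-3,4-bis(methoxymethoxy)phenyl]-5-hydroxyhept-1-en-3-one F6. Dess–Martin oxidation gives (S)-7-(ethynyloxy)-7-[2-geranyl-3,4-bis(methoxymethoxy)phenyl]hept-1-ene-3,5-dione F7. Regitz diazo transfer with 4-acetamidobenzenesulfonyl azide and Et3N at 0 °C, where only the central methylene is deprotonated, gives 21.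

**Step 13.**
- Acid may catalyse addition of the C3′ phenol to the first alkene of the geranyl chain (chroman formation), or cationic cyclisation of the diene.
- Fallback from 26 to 27 without protic acid: Me3SiOTf and 2,2′-bipyridyl in CH2Cl2 at 0 °C convert the aryl MOM ethers, through pyridinium acetal salts, into aryl silyl ethers, giving (S)-2-[2-geranyl-3,4-bis(trimethylsilyloxy)phenyl]-7-(trimethylsilyloxy)chroman-4-one F8. Neutral water then hydrolyses F8 to 27.

## Further compounds

F1 | step 12 | [2-geranyl-3,4-bis(methoxymethoxy)phenyl]boronic acid | CC(C)=CCC/C(C)=C/Cc1c(B(O)O)ccc(OCOC)c1OCOC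
F2 | step 12 | 7-(methoxymethoxy)-4H-chromen-4-one | O=c1ccoc2cc(OCOC)ccc12
F3 | step 12 | (S)-2-[2-geranyl-3,4-bis(methoxymethoxy)phenyl]-7-(methoxymethoxy)chroman-4-one | CC(C)=CCC/C(C)=C/Cc1c([C@@H]2CC(=O)c3ccc(OCOC)cc3O2)ccc(OCOC)c1OCOC
F4 | step 6 | (S)-1-[2-geranyl-3,4-bis(methoxymethoxy)phenyl]-3-(triisopropylsilyloxy)propyl formate | CC(C)=CCC/C(C)=C/Cc1c([C@@H](OC=O)CCO[Si](C(C)C)(C(C)C)C(C)C)ccc(OCOC)c1OCOC
F5 | step 6 | (S)-1-[1-(2,2-dichloroethenyloxy)-3-(triisopropylsilyloxy)propyl]-2-geranyl-3,4-bis(methoxymethoxy)benzene | CC(C)=CCC/C(C)=C/Cc1c([C@@H](OC=C(Cl)Cl)CCO[Si](C(C)C)(C(C)C)C(C)C)ccc(OCOC)c1OCOC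
F6 | step 10 | (7S)-7-(ethynyloxy)-7-[2-geranyl-3,4-bis(methoxymethoxy)phenyl]-5-hydroxyhept-1-en-3-one, both C5 epimers | CC(C)=CCC/C(C)=C/Cc1c([C@@H](OC#C)CC(O)CC(=O)C=C)ccc(OCOC)c1OCOC
F7 | step 10 | (S)-7-(ethynyloxy)-7-[2-geranyl-3,4-bis(methoxymethoxy)phenyl]hept-1-ene-3,5-dione | CC(C)=CCC/C(C)=C/Cc1c([C@@H](OC#C)CC(=O)CC(=O)C=C)ccc(OCOC)c1OCOC
F8 | step 13 | (S)-2-[2-geranyl-3,4-bis(trimethylsilyloxy)phenyl]-7-(trimethylsilyloxy)chroman-4-one | CC(C)=CCC/C(C)=C/Cc1c([C@@H]2CC(=O)c3ccc(O[Si](C)(C)C)cc3O2)ccc(O[Si](C)(C)C)c1O[Si](C)(C)C
A1 | alternative 1 | (6E)-7,11-dimethyldodeca-6,10-diene-2,3-dione | CC(C)=CCC/C(C)=C/CCC(=O)C(C)=O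
A2 | alternative 1 | (6E)-2,3-bis(tert-butyldimethylsilyloxy)-7,11-dimethyldodeca-1,3,6,10-tetraene | C=C(O[Si](C)(C)C(C)(C)C)C(O[Si](C)(C)C(C)(C)C)=CC/C=C(\C)CCC=C(C)C
A3 | alternative 1 | methyl 2-geranyl-3,4-bis(tert-butyldimethylsilyloxy)benzoate | CC(C)=CCC/C(C)=C/Cc1c(C(=O)OC)ccc(O[Si](C)(C)C(C)(C)C)c1O[Si](C)(C)C(C)(C)C
A4 | alternative 2 | (1S,3S)-3-[2-bromo-4-(methoxymethoxy)phenyl]-1-[2-geranyl-3,4-bis(methoxymethoxy)phenyl]propane-1,3-diol | CC(C)=CCC/C(C)=C/Cc1c([C@@H](O)C[C@H](O)c2ccc(OCOC)cc2Br)ccc(OCOC)c1OCOC
A5 | alternative 2 | (2S,4S)-2-[2-geranyl-3,4-bis(methoxymethoxy)phenyl]-7-(methoxymethoxy)chroman-4-ol | CC(C)=CCC/C(C)=C/Cc1c([C@@H]2C[C@H](O)c3ccc(OCOC)cc3O2)ccc(OCOC)c1OCOC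
A6 | alternative 3 | 2-diazo-1-[2-{[2-geranyl-3,4-bis(methoxymethoxy)phenyl]methoxy}-4-(methoxymethoxy)phenyl]ethan-1-one | CC(C)=CCC/C(C)=C/Cc1c(COc2cc(OCOC)ccc2C(=O)C=[N+]=[N-])ccc(OCOC)c1OCOC
A7 | alternative 3 | (S)-2-[2-geranyl-3,4-bis(methoxymethoxy)phenyl]-7-(methoxymethoxy)chroman-4-one | CC(C)=CCC/C(C)=C/Cc1c([C@@H]2CC(=O)c3ccc(OCOC)cc3O2)ccc(OCOC)c1OCOC
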